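The route rests on cutting the central oxazole at O1–C5 and N3–C4. This 2,4-disubstituted ring holds the C6 carbinol on ring C4 (C7), an unsubstituted ring C5–H (C8) and the oxazol-5-ylmethyl arm on ring C2 (C9), so C7–C8 map onto a bromomethyl ketone and O–C9–N onto a primary amide. One silver-assisted Blümlein–Lewy condensation thus joins the finished C1–C8 polyol to 2-(oxazol-5-yl)acetamide and builds the ring, with no metalated oxazole. The precursor is the C1–C8 bromomethyl ketone carrying a C2 benzyl ether, a C3 TBS ether and a C4/C6 benzylidene acetal, which leaves only desilylation, myristoylation and one neutral hydrogenolysis.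

Key step: step 12

Remark on numbering and configuration: C1 is the methyl terminus, C2–C6 the polyol carbons, and C7, C8, C9 are ring C4, C5, C2 of the central oxazole. The target is (2S,3R,4S,6R), that is C2/C3 syn, C3/C4 anti and C4/C6 syn; no stereochemical error was found in the structures.
Remark on the precursor design: the 1,3-diol is carried as a benzylidene acetal in place of an isopropylidene ketal. It withstands the acid set free in the silver step better, and it falls together with the C2 benzyl ether in the last, neutral step, so the C3 ester (flanked by two hydroxyls in the target and able to migrate) never meets aqueous acid.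
Assumption: 2-(1,3-oxazol-5-yl)acetic acid is taken as a purchasable building block.

Step 1
Reactants: 1 ethyl (S)-lactate
Product: 2 ethyl (2S)-2-(benzyloxy)propanoate
Conditions: BnOC(=NH)CCl3, TfOH (cat.), cyclohexane/CH2Cl2, rt
Reagents that add atoms: benzyl 2,2,2-trichloroacetimidate, ClC(Cl)(Cl)C(=N)OCc1ccccc1
Why: Acid-catalysed O-alkylation by a trichloroacetimidate (imidate benzylation) needs no base, so the α-stereocentre of the lactate is carried through unchanged as C2.

Step 2
Reactants: 2 ethyl (2S)-2-(benzyloxy)propanoate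
Product: 3 (2S)-2-(benzyloxy)propanal
Conditions: DIBAL-H, CH2Cl2, −78 °C; Rochelle salt work-up
Reagents that add atoms: none
Why: DIBAL-H partial reduction of an ester stops at the aluminium hemiacetal at −78 °C and gives the α-benzyloxy aldehyde on work-up, which is used at once to avoid racemisation.

Step 3
Reactants: 3 (2S)-2-(benzyloxy)propanal
Product: 4 (3S,4S)-4-(benzyloxy)pent-1-en-3-ol
Conditions: MgBr2·OEt2, CH2Cl2, −78 °C; then CH2=CHMgBr
Reagents that add atoms: vinylmagnesium bromide, C=C[Mg]Br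
Why: Chelation-controlled (Cram-chelate) Grignard addition, in which magnesium bridges the carbonyl and benzyloxy oxygens and the vinyl group attacks anti to the C1 methyl group, should set C3 syn to C2 (3S,4S), the minor anti isomer being removed by chromatography.

Step 4
Reactants: 4 (3S,4S)-4-(benzyloxy)pent-1-en-3-ol
Product: 5 tert-butyl{[(3S,4S)-4-(benzyloxy)pent-1-en-3-yl]oxy}dimethylsilane
Conditions: TBSCl, imidazole, DMF, rt
Reagents that add atoms: tert-butyldimethylsilyl chloride, CC(C)(C)[Si](C)(C)Cl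
Why: Standard silyl ether formation on a secondary alcohol gives a C3 ether that is non-chelating in the later aldol and orthogonal to the benzyl-type groups.

Step 5
Reactants: 5 tert-butyl{[(3S,4S)-4-(benzyloxy)pent-1-en-3-yl]oxy}dimethylsilane
Product: 7 (2R,3S)-3-(benzyloxy)-2-[(tert-butyldimethylsilyl)oxy]butanal, via ozonide 6 (not isolated)
Conditions: O3, CH2Cl2, −78 °C; then PPh3, −78 °C to rt
Reagents that add atoms: ozone, [O-][O+]=O
Why: Ozonolysis with reductive work-up cleaves the terminal alkene to the C4 aldehyde without touching the ethers, and the α-silyloxy aldehyde is taken on crude so that C3 does not epimerise.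

Step 6
Reactants: 8 ethyl pyruvate
Product: 9 ethyl 2-[(trimethylsilyl)oxy]prop-2-enoate
Conditions: TMSCl, Et3N, DMAP (cat.), CH2Cl2, 0 °C to rt; distillation
Reagents that add atoms: chlorotrimethylsilane, C[Si](C)(C)Cl
Why: Soft enolisation and O-silylation of the pyruvate (silyl enol ether formation) gives the 2-silyloxyacrylate, a pyruvate enolate equivalent that supplies C5–C7.

Step 7
Reactants: 7 (2R,3S)-3-(benzyloxy)-2-[(tert-butyldimethylsilyl)oxy]butanal; 9 ethyl 2-[(trimethylsilyl)oxy]prop-2-enoate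
Product: 10 ethyl (4S,5S,6S)-6-(benzyloxy)-5-[(tert-butyldimethylsilyl)oxy]-4-hydroxy-2-oxoheptanoate
Conditions: BF3·OEt2, CH2Cl2, −78 °C; aqueous NaHCO3
Reagents that add atoms: none
Why: Mukaiyama aldol under non-chelating BF3 activation, in which the polar Felkin–Anh (Cornforth) preference of the α-silyloxy aldehyde and the 1,3-anti influence of the β-benzyloxy group reinforce each other, should set C4 anti to C3 (4S).

Step 8
Reactants: 10 ethyl (4S,5S,6S)-6-(benzyloxy)-5-[(tert-butyldimethylsilyl)oxy]-4-hydroxy-2-oxoheptanoate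
Product: 12 ethyl (2R,4S,5S,6S)-6-(benzyloxy)-5-[(tert-butyldimethylsilyl)oxy]-2,4-dihydroxyheptanoate, via diethylboron chelate 11 (not isolated)
Conditions: Et2BOMe, THF/MeOH (4:1), −78 °C; NaBH4, −78 °C; AcOH, then MeOH co-evaporation
Reagents that add atoms: none
Why: Narasaka–Prasad reduction, in which the C4 alkoxide and the C6 ketone are tied in a six-membered boron chelate and hydride is delivered axially, should set C6 syn to C4 (2R in the ester numbering), the activated α-keto group being reduced at −78 °C while the ester stays intact.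

Step 9
Reactants: 12 ethyl (2R,4S,5S,6S)-6-(benzyloxy)-5-[(tert-butyldimethylsilyl)oxy]-2,4-dihydroxyheptanoate
Product: 13 ethyl (2R,4R,6S)-6-{(1R,2S)-2-(benzyloxy)-1-[(tert-butyldimethylsilyl)oxy]propyl}-2-phenyl-1,3-dioxane-4-carboxylate
Conditions: PhCH(OMe)2, CSA (cat.), CH2Cl2, rt
Reagents that add atoms: benzaldehyde dimethyl acetal, COC(OC)c1ccccc1
Why: Acid-catalysed transacetalisation under thermodynamic control gives the 1,3-dioxane of the syn diol as the all-equatorial chair, which fixes the new acetal centre with phenyl cis to both ring substituents and ties the C6 oxygen into a ring.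

Step 10
Reactants: 13 ethyl (2R,4R,6S)-6-{(1R,2S)-2-(benzyloxy)-1-[(tert-butyldimethylsilyl)oxy]propyl}-2-phenyl-1,3-dioxane-4-carboxylate
Product: 15 2-bromo-1-[(2R,4R,6S)-6-{(1R,2S)-2-(benzyloxy)-1-[(tert-butyldimethylsilyl)oxy]propyl}-2-phenyl-1,3-dioxan-4-yl]ethan-1-one, via lithium hemiketal alkoxide 14 (not isolated)
Conditions: CH2Br2, MeLi·LiBr, THF, −78 °C; AcOH quench at −78 °C
Reagents that add atoms: dibromomethane, BrCBr
Why: Acylation of bromomethyllithium generated in situ by Br/Li exchange, a known halomethyllithium route from α-heteroatom esters to halomethyl ketones, stops at the chelated lithium hemiketal 14 at −78 °C, and the acidic quench releases the ketone without exposing C6 to base.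

Step 11
Reactants: 16 2-(1,3-oxazol-5-yl)acetic acid
Product: 18 2-(1,3-oxazol-5-yl)acetamide, via acyl imidazole 17 (not isolated)
Conditions: CDI, THF, rt; then NH3 (7 M in MeOH), rt
Reagents that add atoms: ammonia, N
Why: Activation of the acid as its acyl imidazole and aminolysis by ammonia (CDI amidation) gives the primary amide under conditions that leave the oxazole untouched.

Step 12
Reactants: 15 2-bromo-1-[(2R,4R,6S)-6-{(1R,2S)-2-(benzyloxy)-1-[(tert-butyldimethylsilyl)oxy]propyl}-2-phenyl-1,3-dioxan-4-yl]ethan-1-one; 18 2-(1,3-oxazol-5-yl)acetamide (excess)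
Product: 21 4-[(2S,4R,6S)-6-{(1R,2S)-2-(benzyloxy)-1-[(tert-butyldimethylsilyl)oxy]propyl}-2-phenyl-1,3-dioxan-4-yl]-2-(1,3-oxazol-5-ylmethyl)-1,3-oxazole, via O-alkyl imidate 19 (not isolated), via 4-hydroxyoxazoline 20 (not isolated)
Conditions: AgOTf, 2,6-di-tert-butyl-4-methylpyridine (about 1 equiv), EtOAc, 60 °C, dark
Reagents that add atoms: none
Why: Silver(I) pulls bromide from C8 while the amide oxygen of 18 alkylates that carbon to give the 2-oxoalkyl imidate 19; its nitrogen then adds to the C7 carbonyl to give the 4-hydroxyoxazoline 20, and loss of water aromatises the ring. This is the silver-promoted Blümlein–Lewy (Hantzsch-type) oxazole synthesis from α-halo ketones and primary amides, a known reaction class. The one ring formed is the central oxazole, closed 5-exo-trig by N3 onto ring C4 (C7) after the intermolecular O1–C5 (C8) bond is made, and no stereocentre is created. Regiochemistry needs no control, because the halo ketone dictates that C7 receives nitrogen and C8 oxygen. The step needs O-alkylation of the amide in preference to N-alkylation of an oxazole nitrogen, and retention at C6; the much higher nucleophilicity of the amide oxygen and the excess of 18 serve the first, the non-basic medium and the C6–H locked in the dioxane chair the second. The hindered pyridine takes up the triflic acid, so the benzylidene acetal and the silyl ether should persist while the medium stays acidic enough for the dehydration.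

Step 13
Reactants: 21 4-[(2S,4R,6S)-6-{(1R,2S)-2-(benzyloxy)-1-[(tert-butyldimethylsilyl)oxy]propyl}-2-phenyl-1,3-dioxan-4-yl]-2-(1,3-oxazol-5-ylmethyl)-1,3-oxazole
Product: 22 4-[(2S,4R,6S)-6-[(1R,2S)-2-(benzyloxy)-1-hydroxypropyl]-2-phenyl-1,3-dioxan-4-yl]-2-(1,3-oxazol-5-ylmethyl)-1,3-oxazole
Conditions: TBAF, THF, 0 °C to rt
Reagents that add atoms: none
Why: Fluoride-mediated desilylation frees only the C3 hydroxyl, since the benzyl ether, the benzylidene acetal and both oxazoles are inert to fluoride.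

Step 14
Reactants: 22 4-[(2S,4R,6S)-6-[(1R,2S)-2-(benzyloxy)-1-hydroxypropyl]-2-phenyl-1,3-dioxan-4-yl]-2-(1,3-oxazol-5-ylmethyl)-1,3-oxazole
Product: 23 (1R,2S)-2-(benzyloxy)-1-[(2S,4S,6R)-6-{2-[(1,3-oxazol-5-yl)methyl]-1,3-oxazol-4-yl}-2-phenyl-1,3-dioxan-4-yl]propyl tetradecanoate
Conditions: C13H27COCl, Et3N, DMAP (cat.), CH2Cl2, 0 °C to rt
Reagents that add atoms: tetradecanoyl (myristoyl) chloride, CCCCCCCCCCCCCC(=O)Cl
Why: DMAP-catalysed acylation with the acid chloride (nucleophilic catalysis) esterifies the single free hydroxyl at C3, so the site of the myristate is fixed by the protecting-group pattern.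

Step 15
Reactants: 23 (1R,2S)-2-(benzyloxy)-1-[(2S,4S,6R)-6-{2-[(1,3-oxazol-5-yl)methyl]-1,3-oxazol-4-yl}-2-phenyl-1,3-dioxan-4-yl]propyl tetradecanoate
Product: 24 (2S,3R,4S,6R)-2,4,6-trihydroxy-6-{2-[(1,3-oxazol-5-yl)methyl]-1,3-oxazol-4-yl}hexan-3-yl tetradecanoate
Conditions: H2 (1 atm), Pd(OH)2/C, EtOAc/EtOH, rt
Reagents that add atoms: none
Why: Catalytic hydrogenolysis of the benzyl ether and of the benzylidene acetal (benzylic C–O cleavage) under neutral conditions frees the C2, C4 and C6 hydroxyls in one operation without acid or base, so the C3 ester should not migrate and the oxazoles and the ester are not reduced.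

Compound list
1 | ethyl (S)-lactate | CCOC(=O)[C@H](C)O | starting material
2 | ethyl (2S)-2-(benzyloxy)propanoate | CCOC(=O)[C@H](C)OCc1ccccc1 | intermediate
3 | (2S)-2-(benzyloxy)propanal | O=C[C@H](C)OCc1ccccc1 | intermediate
4 | (3S,4S)-4-(benzyloxy)pent-1-en-3-ol (C2/C3 syn) | O[C@H]([C@H](C)OCc1ccccc1)C=C | intermediate
5 | tert-butyl{[(3S,4S)-4-(benzyloxy)pent-1-en-3-yl]oxy}dimethylsilane | CC(C)(C)[Si](C)(C)O[C@H]([C@H](C)OCc1ccccc1)C=C | intermediate
6 | ozonide (1,2,4-trioxolane) of 5; ring carbon configuration undefined | CC(C)(C)[Si](C)(C)O[C@H]([C@H](C)OCc1ccccc1)C1OCOO1 | intermediate (not isolated)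
7 | (2R,3S)-3-(benzyloxy)-2-[(tert-butyldimethylsilyl)oxy]butanal | CC(C)(C)[Si](C)(C)O[C@H]([C@H](C)OCc1ccccc1)C=O | intermediate
8 | ethyl pyruvate | CCOC(=O)C(C)=O | starting material
9 | ethyl 2-[(trimethylsilyl)oxy]prop-2-enoate | CCOC(=O)C(=C)O[Si](C)(C)C | intermediate
10 | ethyl (4S,5S,6S)-6-(benzyloxy)-5-[(tert-butyldimethylsilyl)oxy]-4-hydroxy-2-oxoheptanoate | CC(C)(C)[Si](C)(C)O[C@H]([C@H](C)OCc1ccccc1)[C@@H](O)CC(=O)C(=O)OCC | intermediate
11 | diethylboron chelate of 10 (C4–O–BEt2 borinate, boron coordinated to the C6 ketone) | CC(C)(C)[Si](C)(C)O[C@H]([C@H](C)OCc1ccccc1)[C@@H](OB(CC)CC)CC(=O)C(=O)OCC | intermediate (not isolated)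
12 | ethyl (2R,4S,5S,6S)-6-(benzyloxy)-5-[(tert-butyldimethylsilyl)oxy]-2,4-dihydroxyheptanoate | CC(C)(C)[Si](C)(C)O[C@H]([C@H](C)OCc1ccccc1)[C@@H](O)C[C@@H](O)C(=O)OCC | intermediate
13 | ethyl (2R,4R,6S)-6-{(1R,2S)-2-(benzyloxy)-1-[(tert-butyldimethylsilyl)oxy]propyl}-2-phenyl-1,3-dioxane-4-carboxylate (all-cis dioxane) | CC(C)(C)[Si](C)(C)O[C@H]([C@H](C)OCc1ccccc1)[C@@H]1C[C@@H](O[C@H](c2ccccc2)O1)C(=O)OCC | intermediate
14 | lithium hemiketal alkoxide from 13 and bromomethyllithium; hemiketal carbon configuration undefined | CC(C)(C)[Si](C)(C)O[C@H]([C@H](C)OCc1ccccc1)[C@@H]1C[C@@H](O[C@H](c2ccccc2)O1)C([O-])(OCC)CBr.[Li+] | intermediate (not isolated)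
15 | 2-bromo-1-[(2R,4R,6S)-6-{(1R,2S)-2-(benzyloxy)-1-[(tert-butyldimethylsilyl)oxy]propyl}-2-phenyl-1,3-dioxan-4-yl]ethan-1-one (key-step precursor) | CC(C)(C)[Si](C)(C)O[C@H]([C@H](C)OCc1ccccc1)[C@@H]1C[C@@H](O[C@H](c2ccccc2)O1)C(=O)CBr | intermediate
16 | 2-(1,3-oxazol-5-yl)acetic acid | OC(=O)Cc1cnco1 | starting material
17 | 1-[2-(1,3-oxazol-5-yl)acetyl]imidazole | O=C(Cc1cnco1)n1ccnc1 | intermediate (not isolated)
18 | 2-(1,3-oxazol-5-yl)acetamide | NC(=O)Cc1cnco1 | intermediate
19 | O-(2-oxoalkyl) imidate from 15 and 18 (shown as free base) | CC(C)(C)[Si](C)(C)O[C@H]([C@H](C)OCc1ccccc1)[C@@H]1C[C@@H](O[C@H](c2ccccc2)O1)C(=O)COC(=N)Cc1cnco1 | intermediate (not isolated)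
20 | 4-hydroxy-4,5-dihydrooxazole from 19; carbinolamine carbon configuration undefined | CC(C)(C)[Si](C)(C)O[C@H]([C@H](C)OCc1ccccc1)[C@@H]1C[C@@H](O[C@H](c2ccccc2)O1)C1(O)COC(Cc2cnco2)=N1 | intermediate (not isolated)
21 | 4-[(2S,4R,6S)-6-{(1R,2S)-2-(benzyloxy)-1-[(tert-butyldimethylsilyl)oxy]propyl}-2-phenyl-1,3-dioxan-4-yl]-2-(1,3-oxazol-5-ylmethyl)-1,3-oxazole (key-step product) | CC(C)(C)[Si](C)(C)O[C@H]([C@H](C)OCc1ccccc1)[C@@H]1C[C@@H](O[C@H](c2ccccc2)O1)c1coc(Cc2cnco2)n1 | intermediate
22 | 4-[(2S,4R,6S)-6-[(1R,2S)-2-(benzyloxy)-1-hydroxypropyl]-2-phenyl-1,3-dioxan-4-yl]-2-(1,3-oxazol-5-ylmethyl)-1,3-oxazole | O[C@H]([C@H](C)OCc1ccccc1)[C@@H]1C[C@@H](O[C@H](c2ccccc2)O1)c1coc(Cc2cnco2)n1 | intermediate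
23 | (1R,2S)-2-(benzyloxy)-1-[(2S,4S,6R)-6-{2-[(1,3-oxazol-5-yl)methyl]-1,3-oxazol-4-yl}-2-phenyl-1,3-dioxan-4-yl]propyl tetradecanoate | CCCCCCCCCCCCCC(=O)O[C@H]([C@H](C)OCc1ccccc1)[C@@H]1C[C@@H](O[C@H](c2ccccc2)O1)c1coc(Cc2cnco2)n1 | intermediate
24 | (2S,3R,4S,6R)-2,4,6-trihydroxy-6-{2-[(1,3-oxazol-5-yl)methyl]-1,3-oxazol-4-yl}hexan-3-yl tetradecanoate | CCCCCCCCCCCCCC(=O)O[C@H]([C@H](C)O)[C@@H](O)C[C@@H](O)c1coc(Cc2cnco2)n1 | target

Total step count: 15 (13 on the main line, plus one step each for enolsilane 9 and amide 18).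
Longest linear sequence: 13 steps (steps 1–5, 7–10, 12–15).

Steps most likely to fail

Step 12 (oxazole annulation). The acid and heat of the silver step may strip the acetal or the silyl ether, the silver-activated halo ketone may alkylate an oxazole nitrogen in place of the amide oxygen, or the sequence may stall before dehydration. The fallback is a two-stage Davidson oxazole synthesis that forms the same two bonds. It sets out from 15 and uses acid 16: the caesium salt of 16 (Cs2CO3, DMF, rt) displaces the bromide to give the α-acyloxy ketone 2-[(2R,4R,6S)-6-{(1R,2S)-2-(benzyloxy)-1-[(tert-butyldimethylsilyl)oxy]propyl}-2-phenyl-1,3-dioxan-4-yl]-2-oxoethyl 2-(1,3-oxazol-5-yl)acetate F1. Heating F1 with NH4OAc in AcOH at 80–90 °C lets ammonia condense with the C7 ketone, the nitrogen add to the ester carbonyl and water leave. The fallback comes back to the route at 21.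

Step 10 (ester to bromomethyl ketone). The tetrahedral intermediate may collapse before the quench and take up a second carbenoid, the carbenoid may decompose before it is trapped, or methyllithium may attack the ester directly. The fallback sets out from 13 and avoids the carbenoid. MeNH(OMe)·HCl and i-PrMgCl (THF, −20 °C) give the Weinreb amide (2R,4R,6S)-6-{(1R,2S)-2-(benzyloxy)-1-[(tert-butyldimethylsilyl)oxy]propyl}-N-methoxy-N-methyl-2-phenyl-1,3-dioxane-4-carboxamide F2. MeMgBr (THF, 0 °C) gives the methyl ketone 1-[(2R,4R,6S)-6-{(1R,2S)-2-(benzyloxy)-1-[(tert-butyldimethylsilyl)oxy]propyl}-2-phenyl-1,3-dioxan-4-yl]ethan-1-one F3. Kinetic enolisation on the methyl side with silylation (LiHMDS, TMSCl, THF, −78 °C) gives the silyl enol ether [(1-{(2R,4R,6S)-6-[(1R,2S)-2-(benzyloxy)-1-[(tert-butyldimethylsilyl)oxy]propyl]-2-phenyl-1,3-dioxan-4-yl}ethenyl)oxy]trimethylsilane F4. Bromination of F4 with NBS (THF, −78 to 0 °C) comes back to the route at 15.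

Step 9 (benzylidene acetal formation). Under acid the C4 hydroxyl may lactonise onto the ester (γ-lactone formation) faster than the acetal closes. The fallback sets out from 12 and never exposes a free hydroxyl to acid. Silylation (TMSCl, imidazole, CH2Cl2, 0 °C) gives the bis(trimethylsilyl) ether ethyl (2R,4S,5R,6S)-6-(benzyloxy)-5-[(tert-butyldimethylsilyl)oxy]-2,4-bis[(trimethylsilyl)oxy]heptanoate F5. Noyori acetalisation of F5 (PhCHO, TMSOTf cat., CH2Cl2, −78 °C) comes back to the route at 13.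

Further compounds
F1 | step 12 | 2-[(2R,4R,6S)-6-{(1R,2S)-2-(benzyloxy)-1-[(tert-butyldimethylsilyl)oxy]propyl}-2-phenyl-1,3-dioxan-4-yl]-2-oxoethyl 2-(1,3-oxazol-5-yl)acetate | CC(C)(C)[Si](C)(C)O[C@H]([C@H](C)OCc1ccccc1)[C@@H]1C[C@@H](O[C@H](c2ccccc2)O1)C(=O)COC(=O)Cc1cnco1
F2 | step 10 | (2R,4R,6S)-6-{(1R,2S)-2-(benzyloxy)-1-[(tert-butyldimethylsilyl)oxy]propyl}-N-methoxy-N-methyl-2-phenyl-1,3-dioxane-4-carboxamide | CC(C)(C)[Si](C)(C)O[C@H]([C@H](C)OCc1ccccc1)[C@@H]1C[C@@H](O[C@H](c2ccccc2)O1)C(=O)N(C)OC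
F3 | step 10 | 1-[(2R,4R,6S)-6-{(1R,2S)-2-(benzyloxy)-1-[(tert-butyldimethylsilyl)oxy]propyl}-2-phenyl-1,3-dioxan-4-yl]ethan-1-one | CC(C)(C)[Si](C)(C)O[C@H]([C@H](C)OCc1ccccc1)[C@@H]1C[C@@H](O[C@H](c2ccccc2)O1)C(C)=O
F4 | step 10 | [(1-{(2R,4R,6S)-6-[(1R,2S)-2-(benzyloxy)-1-[(tert-butyldimethylsilyl)oxy]propyl]-2-phenyl-1,3-dioxan-4-yl}ethenyl)oxy]trimethylsilane | CC(C)(C)[Si](C)(C)O[C@H]([C@H](C)OCc1ccccc1)[C@@H]1C[C@@H](O[C@H](c2ccccc2)O1)C(=C)O[Si](C)(C)C
F5 | step 9 | ethyl (2R,4S,5R,6S)-6-(benzyloxy)-5-[(tert-butyldimethylsilyl)oxy]-2,4-bis[(trimethylsilyl)oxy]heptanoate | CC(C)(C)[Si](C)(C)O[C@H]([C@H](C)OCc1ccccc1)[C@@H](O[Si](C)(C)C)C[C@@H](O[Si](C)(C)C)C(=O)OCC
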